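The numbers in the tables are calculated for substances that don't exist; scatter was added.

**Counting turnovers.** The rate constants of this flask are unknown, but its charges can be counted, on this text's own reckoning that each catalytic turnover spends one reagent on either one starting material or one second substrate. The turnover budget, reagent charged over catalyst charged, is 20.0 per catalyst. The demand is 20.0 for starting material and 10.0 for second substrate, 30.0 together, so the budget is smaller than the demand and the count ends with substrate unserved.

| flask | starting material | second substrate | reagent | free catalyst | temperature | remark | time |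
|---|---|---|---|---|---|---|---|
| midnight | 0.020 M | 0.50 equiv | 1 equiv | 5 mol% | 0 °C | the very flask that is asked about, followed so far |  |
| summer | 0.020 M | 0.50 equiv | 1 equiv | 10 mol% | 0 °C | run made earlier |  |
| flask | 0.020 M | 0.500 equiv | 1.00 equiv | 5 mol% | 0 °C |  | 20 h |

midnight run (percent of the starting material charged)

| time / h | target / % | starting material / % |
|---|---|---|
| 1.00 | 19.7 | 52.6 |
| 3.00 | 14.4 | 42.3 |
| 6.00 | 14.8 | 43.0 |
| 8.00 | 13.4 | 43.8 |
| 12.0 | 15.6 | 42.1 |
| 15.0 | 14.5 | 41.6 |
| 20.0 | 14.6 | 42.5 |

summer run (percent of the starting material charged)

| time / min | target / % | starting material / % |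
|---|---|---|
| 2.50 | 6.3 | 89.2 |
| 8.00 | 17.7 | 78.5 |
| 15.0 | 25.6 | 63.8 |
| 20.0 | 26.9 | 58.2 |
| 30.0 | 25.1 | 48.7 |
| 40.0 | 24.4 | 47.3 |
| 50.0 | 20.4 | 41.4 |

(scatter of a reading: 1 percentage point)

- target taken out counts as made
- the earlier runs do not show what temperature does; that part of a forecast is a guess
- additions bring no volume worth counting

- Friday's: at 20 h take out 90% of the target then present, then wait 10 h
- Sunday's: at 20 h add reagent, 50.0% of the amount charged, then wait 10 h
- Tuesday's: at 20 h raise the temperature by 15 K, then wait 10 h
- Thursday's: at 20 h add free catalyst, 50.0% of the amount charged, then wait 10 h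
- Wednesday's: change nothing and wait 10 h more

- target, in percent of the starting material first charged, at 20 h
- the option that brings most further target ("none" if no option brings more than 2 percentage points) (Friday's / Sunday's / Tuesday's / Thursday's / Wednesday's / none)
- target present, with what was taken out counted in, in percent of the starting material first charged, after Tuesday's
- target present, with what was taken out counted in, in percent of the starting material first charged, after Thursday's

**Two extremes.** If reagent served starting material and nothing else, the budget would just cover its 20.0 turnovers and the midnight flask would end without starting material. If second substrate were served first, it would take 10.0 and starting material would stop at 50.0%. Both draw on the same reagent, so the midnight flask should stop between these extremes. Its readings from 3.00 h onward average 42.5% starting material, lower than that upper extreme, and 14.6% target. If the budget of the midnight flask is spent, these readings count 11.5 turnovers for starting material and the other 8.51 for second substrate, and target reads 25.3% of the starting material consumed, all within the scatter of the readings. The summer run, with budget 10.0 and demand 15.0, keeps the same proportion of budget to demand and reads 41.4% starting material at 50.0 min.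

**Own reckoning.** Target at 20 h is taken as 14.6%. Thursday's and Friday's add no reagent, so this count expects no further target from either. Sunday's adds 10.0 turnovers, which brings the budget level with the demand. Second substrate takes 1.49 of them and starting material the remaining 8.51, which at that share gives 11 percentage points more target. Tuesday's stays a guess, so the choice here is Sunday's.

**The forecast.** It gives 14.6% target, 14.6% after Tuesday's, 14.6% after Thursday's, and none as the best option, holding that “more catalyst, heat or removing target do nothing” and that “More reagent would hurt”. On Sunday's it differs from the reckoning above.

**Result.** The flask holds 13.8% target at 20 h. The best option is Tuesday's, with 14 points more and 28.2% in all, against 10 points from Sunday's and 13.8% after Thursday's. At 20.0 h the flask holds 0% of its reagent, the limiting reagent, and 42.8% isomer of the product.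

    reagent + catalyst intermediate B → free catalyst + second product (k = 0.830 L mol⁻¹ s⁻¹, Ea = 43.0 kJ mol⁻¹)
    target ⇌ isomer of the product (K = 3.10, k = 7.50 × 10⁻⁴ s⁻¹, Ea = 90.0 kJ mol⁻¹, ΔH = −49.0 kJ mol⁻¹)
    starting material + free catalyst ⇌ catalyst intermediate A (K = 24.0 L mol⁻¹, k = 0.760 L mol⁻¹ s⁻¹, Ea = 43.0 kJ mol⁻¹, ΔH = −19.0 kJ mol⁻¹)
    reagent + catalyst intermediate A → free catalyst + target (k = 3.00 L mol⁻¹ s⁻¹, Ea = 37.0 kJ mol⁻¹)
    second substrate + free catalyst ⇌ catalyst intermediate B (K = 250 L mol⁻¹, k = 1.70 L mol⁻¹ s⁻¹, Ea = 37.0 kJ mol⁻¹, ΔH = 26.0 kJ mol⁻¹)
    (constants at 0 °C)

**Neighbour flask.** With 1.70 equiv of reagent the budget is 34.0 against the same demand of 30.0, which leaves 4.00 turnovers, or 11.8% of that flask's reagent charge. That flask stands at 20.0 h with 0% starting material and 11.8% of its reagent.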